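## Retrosynthetic overview

1. The two cis methyl groups are treated as the remnant of a CH2–S–CH2 bridge: the target comes, by C–S hydrogenolysis, from a cis-fused 2,4-diaryl-3-oxa-7-thiabicyclo[3.3.0]octane with both aryls exo.
2. That bicycle is cut at the C8–C8' bond and at both benzylic C–O bonds (oxidative phenol coupling, water as oxygen source), giving an acyclic bis[(E)-sinapyl] sulfide.
3. The sulfide comes from two molecules of 4-allyl-2,6-dimethoxyphenol and Na2S, through 1,8-addition to a vinyl quinone methide.
4. Ring order: thiolane (one C–C bond) and tetrahydrofuran (two C–O bonds) form together in one operation; the thiolane is excised in the last step; both arene rings are bought.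

Assumption: the SMILES encodes the (2S,3S,4R,5R) isomer (aryls cis to each other, methyls cis to each other, aryl/methyl trans); with two identical aryls this is a meso, achiral compound, so only relative configuration has to be controlled.

## Route

Step 1
Reactants: 1 4-allyl-2,6-dimethoxyphenol (2 equiv)
Product: 4 bis[(E)-3-(4-hydroxy-3,5-dimethoxyphenyl)prop-2-en-1-yl] sulfide, via vinyl quinone methide 2 (not isolated), via sinapyl thiol 3 (not isolated)
Conditions: Ag2O (1.5 equiv per phenol), toluene, 20 °C, 1 h; filter (Celite, N2); filtrate added at 0 °C to Na2S·9H2O (0.5 equiv per phenol) in DMF; 0 → 20 °C, 1 h; aq NH4Cl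
Reagents that add atoms: sodium sulfide (used as Na2S·9H2O), [Na+].[Na+].[S-2]
Why: Ag2O dehydrogenates the 4-allylphenol to the cross-conjugated vinyl quinone methide 2 (a known oxidation of 4-allylphenols), and sulfide, then thiolate 3, add by vinylogous thia-Michael (1,8-conjugate) addition at the terminal carbon, which re-aromatises the ring and leaves the conjugated (E)-styrene; benzylic 1,6-adducts can revert through the phenolate, so the linear (E,E)-sulfide is the expected thermodynamic product, and no stereocentre is formed.

Step 2
Reactants: 4 bis[(E)-3-(4-hydroxy-3,5-dimethoxyphenyl)prop-2-en-1-yl] sulfide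
Product: 7 (1S,3R,3aR,6aS)-1,3-bis(4-hydroxy-3,5-dimethoxyphenyl)tetrahydro-1H,3H-thieno[3,4-c]furan (meso; cis-fused; both aryls exo), via bis-quinone methide 5 (not isolated), via hydroxy quinone methide 6 (not isolated)
Conditions: 4 added over 4 h to FeCl3·6H2O (2.5 equiv), acetone–H2O 3:1, N2, 20 °C, final 3 mM; then 2 h
Reagents that add atoms: water, O
Why: Proposed new method: two one-electron oxidations by FeCl3 (trivalent iron) give phenoxyl radicals with spin at C8, and the tether allows only 8–8' coupling (five-membered ring; 8–O–4' is geometrically impossible and the 5-positions carry OMe) to give bis-quinone methide 5, water adds to one quinone methide (6) and the new benzylic hydroxyl closes 5-exo on the other, so thiolane and tetrahydrofuran form in the same operation; only the cis-thiolane can close to the strain-free cis-fused bicycle (a stacked approach of the two arms should favour it) and the aryls should settle exo because ring closure is reversible through the quinone methide under the acidic conditions, which sets all four stereocentres in the meso relationship of the target; the closest known reaction type is the oxidative 8–8' dehydrodimerisation of sinapyl alcohol to syringaresinol and of 4-propenylsyringol in water to 2,5-diaryl-3,4-dimethyltetrahydrofurans.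

Step 3
Reactants: 7 (1S,3R,3aR,6aS)-1,3-bis(4-hydroxy-3,5-dimethoxyphenyl)tetrahydro-1H,3H-thieno[3,4-c]furan
Product: 8 Fragransin B1, (2S,3S,4R,5R)-2,5-bis(4-hydroxy-3,5-dimethoxyphenyl)-3,4-dimethyltetrahydrofuran (meso)
Conditions: Raney Ni (W-2, washed neutral, excess), EtOH–THF 1:1, 20 → 50 °C, 2 h
Reagents that add atoms: none
Why: Raney Ni reductive desulfurisation (Mozingo-type C–S hydrogenolysis) cleaves both C–S bonds at the CH2 carbons, which are not stereocentres, so the bridge becomes the two cis methyl groups and the four ring stereocentres set in step 2 are untouched.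

## Compound list

1 | 4-allyl-2,6-dimethoxyphenol | C=CCc1cc(OC)c(O)c(OC)c1 | starting material
2 | 4-allylidene-2,6-dimethoxycyclohexa-2,5-dien-1-one (vinyl quinone methide) | C=CC=C1C=C(OC)C(=O)C(OC)=C1 | intermediate
3 | (E)-3-(4-hydroxy-3,5-dimethoxyphenyl)prop-2-ene-1-thiol (sinapyl thiol, present as thiolate) | COc1cc(/C=C/CS)cc(OC)c1O | intermediate
4 | bis[(E)-3-(4-hydroxy-3,5-dimethoxyphenyl)prop-2-en-1-yl] sulfide | COc1cc(/C=C/CSC/C=C/c2cc(OC)c(O)c(OC)c2)cc(OC)c1O | intermediate
5 | cis-3,4-bis[(3,5-dimethoxy-4-oxocyclohexa-2,5-dien-1-ylidene)methyl]thiolane (meso bis-quinone methide) | O=C1C(OC)=CC(=C[C@H]2CSC[C@H]2C=C3C=C(OC)C(=O)C(OC)=C3)C=C1OC | intermediate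
6 | cis-3-[hydroxy(4-hydroxy-3,5-dimethoxyphenyl)methyl]-4-[(3,5-dimethoxy-4-oxocyclohexa-2,5-dien-1-ylidene)methyl]thiolane (carbinol centre either configuration) | COc1cc(C(O)[C@H]2CSC[C@H]2C=C3C=C(OC)C(=O)C(OC)=C3)cc(OC)c1O | intermediate
7 | (1S,3R,3aR,6aS)-1,3-bis(4-hydroxy-3,5-dimethoxyphenyl)tetrahydro-1H,3H-thieno[3,4-c]furan (meso; cis-fused 3-oxa-7-thiabicyclo[3.3.0]octane; aryls cis to each other and trans to the CH2S arms) | COc1cc([C@H]2O[C@@H](c3cc(OC)c(O)c(OC)c3)[C@H](CSC4)[C@@H]24)cc(OC)c1O | intermediate
8 | Fragransin B1, (2S,3S,4R,5R)-2,5-bis(4-hydroxy-3,5-dimethoxyphenyl)-3,4-dimethyltetrahydrofuran | COc1cc([C@H]2O[C@@H](c3cc(OC)c(O)c(OC)c3)[C@H](C)[C@@H]2C)cc(OC)c1O | target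

## Step count and risks

Total step count: 3. Longest linear sequence: 3.

Steps most likely to fail, most risky first:

**Step 2** (untested oxidative bicyclisation; risks are intermolecular coupling, a trans-thiolane that cannot close, or aryl attack on the quinone methide). The fallback sets out from 4 and returns at 7. Direct irradiation of 4 (hν 300 nm, degassed MeCN, 5 mM) gives, by intramolecular [2+2] photocycloaddition of the two styrene arms, the cyclobutane cis-fused 6,7-bis(4-hydroxy-3,5-dimethoxyphenyl)-3-thiabicyclo[3.2.0]heptane F3. Its ring fusion is necessarily cis, which fixes the C8/C8' relationship before any oxidation. F3 is then oxidised with FeCl3·6H2O (2.2 equiv, aqueous acetone). The phenoxyl radical breaks the strained bis-benzylic C–C bond to give the cis bis-quinone methide 5, which hydrates and closes to 7 as in the main route.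

**Step 1** (regiochemistry of sulfur addition to the vinyl quinone methide, or reduction of the quinone methide by sulfide). The fallback sets out from 1 and returns at 4. Compound 1 is oxidised as before to 2, which is trapped with acetic acid (an oxygen nucleophile precedented for this 1,8-addition) to give (E)-sinapyl acetate F1. Allylic substitution of F1 with potassium thioacetate (CH3COSK), catalysed by Pd(PPh3)4 (zerovalent palladium; π-allyl intermediate, attack at the unhindered terminus), gives S-[(E)-sinapyl] thioacetate F2. Methanolysis of F2 (K2CO3, MeOH–THF) in the presence of a second equivalent of F1 and Pd(PPh3)4 releases the thiolate, which is allylated in the same way to give 4.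

**Step 3** (basic Raney Ni can open the p-hydroxybenzyl ether through the phenolate and a quinone methide, leading to C–O hydrogenolysis or epimerisation). The fallback sets out from 7 and returns at 8. Both phenols are acetylated (Ac2O, pyridine) to the diacetate of 7, F4, which cannot form a quinone methide. Desulfurisation of F4 with neutral Raney Ni in EtOAc–EtOH gives Fragransin B1 diacetate F5. Methanolysis of F5 (K2CO3, MeOH, 20 °C) gives 8.

## Further compounds

F1 | step 1 | (E)-3-(4-hydroxy-3,5-dimethoxyphenyl)prop-2-en-1-yl acetate (sinapyl acetate) | COc1cc(/C=C/COC(C)=O)cc(OC)c1O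
F2 | step 1 | S-[(E)-3-(4-hydroxy-3,5-dimethoxyphenyl)prop-2-en-1-yl] ethanethioate | COc1cc(/C=C/CSC(C)=O)cc(OC)c1O
F3 | step 2 | cis-fused 6,7-bis(4-hydroxy-3,5-dimethoxyphenyl)-3-thiabicyclo[3.2.0]heptane (C6/C7 configuration as formed, not needed) | COc1cc(C2C(c3cc(OC)c(O)c(OC)c3)[C@@H]3CSC[C@H]23)cc(OC)c1O
F4 | step 3 | (1S,3R,3aR,6aS)-1,3-bis(4-acetoxy-3,5-dimethoxyphenyl)tetrahydro-1H,3H-thieno[3,4-c]furan (diacetate of 7) | COc1cc([C@H]2O[C@@H](c3cc(OC)c(OC(C)=O)c(OC)c3)[C@H](CSC4)[C@@H]24)cc(OC)c1OC(C)=O
F5 | step 3 | (2S,3S,4R,5R)-2,5-bis(4-acetoxy-3,5-dimethoxyphenyl)-3,4-dimethyltetrahydrofuran (Fragransin B1 diacetate) | COc1cc([C@H]2O[C@@H](c3cc(OC)c(OC(C)=O)c(OC)c3)[C@H](C)[C@@H]2C)cc(OC)c1OC(C)=O
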